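(The earlier runs and the new flask come from a simulation with made-up constants; noise was put on by code.)

Late in the runs, at 2.50 min, beta shows 49% product and gamma 42%. The question, though, is put at the other end of the curve.

in all of them: starting material 0.30 M; free catalyst 15 mM
- beta: reagent 0.60 M; protic impurity 0.42 M; run made earlier
- gamma: reagent 0.60 M; protic impurity 0.66 M; run made earlier
- flask: reagent 0.600 M; protic impurity 0.300 M

| run | time / min | product / % | starting material / % |
|---|---|---|---|
| beta | 0.200 | 1 | 52 |
| beta | 0.333 | 6 | 41 |
| beta | 0.667 | 15 | 28 |
| beta | 1.33 | 29 | 12 |
| beta | 2.50 | 49 | 0 |
| gamma | 0.200 | 0 | 51 |
| gamma | 0.667 | 14 | 21 |
| gamma | 1.00 | 18 | 13 |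
| gamma | 1.50 | 28 | 10 |
| gamma | 2.50 | 42 | 4 |

(standard deviation of a reading: 2 percentage points)

- apparent order in reagent when 10% of the starting material are converted (percent change of the rate of making product for one percent more reagent charged)
- apparent order in free catalyst when 10% of the starting material are converted (percent change of the rate of making product for one percent more free catalyst charged)

- the analysis behind the earlier runs scatters by 2 percentage points, standard deviation
- no earlier run changes the charge of free catalyst; that part of a forecast is a guess
- no earlier run changes the charge of reagent; that part of a forecast is a guess

Conversion counts starting material, not product, so I time the mark from the first fall in beta, taken as one exponential: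

mark time = 0.200 min × ln(90.0%) / ln(52%) = 0.0322 min

This mark time, my estimate of the time the flask needs to lose 10% of its starting material, is what I carry. Gamma, with more impurity, reads 51% at that first reading, so I use the figure for the flask too.

The mark comes earlier than that reading, where beta still holds 1% product, within the scatter of 2 percentage points of none. The mark therefore lies inside the lag, the induction period.

Neither charge was varied in the earlier runs, so I bracket the flask with two extremes.

Steady stream: stock passes on as fast as it forms. If its forming runs on catalyst, the order in catalyst is 1, and if reagent passes it on without changing the flow, its order is 0.

Very start of the lag: if the first fall runs on catalyst, more catalyst shortens the time to the mark in proportion. If a second stage also runs on catalyst, what it has built by the mark stays the same, so the order in catalyst is 0. If that stock at the mark does not depend on reagent, rate ∝ [reagent] and its order is 1.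

As a rough weight I take the mark's place in the lag, with the first reading of beta standing in for the lag's end:

weight = 0.0322 min / 0.200 min = 0.161

My reckoning for the flask is thus 0.839 in reagent and 0.161 in catalyst.

The forecast differs, with 0.4 (−0.1 to 1.2) in reagent and 0.9 (0.3 to 1.3) in catalyst, and says “Both are guesses, so the ranges are wide.”

The flask gives 0.92 in reagent and 0.35 in free catalyst.

    starting material + protic impurity → quenched substrate (k = 0.0342 /M/s)
    reagent + catalyst intermediate → free catalyst + product (k = 0.274 /M/s)
    free catalyst + open intermediate ⇌ catalyst intermediate (K = 95.0 /M, k = 2.15 /M/s)
    starting material + free catalyst ⇌ free catalyst + open intermediate (K = 1.84, k = 4.42 /M/s)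

The flask passes 10% conversion at 0.0237 min, against my mark time of 0.0322 min, while catalyst intermediate goes on to product at 9.9 /min with reagent as charged, a life by that step alone of 0.101 min, which is longer than either time. Free catalyst turns starting material over at 80 /min with starting material as charged, and doubling the free catalyst multiplies the rate by 1.20.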